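**Numbering and assumption**

- Core atoms are numbered as in 2,6-diaryl-3,7-dioxabicyclo[3.3.0]octane and keep their labels in every intermediate. ArA = 3-hydroxy-4,5-dimethoxyphenyl (benzyl-protected until the last step) on C2; ArB = 3,4,5-trimethoxyphenyl on C6. Ring 1 = C1–C2–O3–C4–C5; ring 2 = C5–C6–O7–C8–C1.
- Assumption: the (R)-configured tert-butyl phosphinooxazoline ligand is taken to deliver the (2S)-dihydrofuran 10, by analogy with simple aryl triflates, where the C2 priorities are the same; if the sense of induction is opposite for triflate 8, the (S)-ligand is used.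

## Analysis of the target

Target 17 is a furofuran lignan: a cis-fused 3,7-dioxabicyclo[3.3.0]octane in which ring 1 and ring 2 share the C1–C5 bond, with ArA on C2 and ArB on C6. The four stereocentres are contiguous, (1R,2S,5R,6S): the ring fusion is cis and each aryl group is exo, that is, trans to the ring bond leaving the neighbouring bridgehead (ArA trans to C1–C8, ArB trans to C5–C4). The core has a twofold pseudo-symmetry, but the aryl groups differ by one O-methyl group, so the halves cannot come from a dimerisation and the single phenol must be told apart from five methyl ethers. The sensitive sites are the benzylic ether bonds C2–O3 and C6–O7, which ionise under protic or Lewis acids (epimerisation to endo-aryl isomers) and can be cut by hydrogenolysis, and the electron-rich arenes, which are easily oxidised. The difficulty is to set four adjacent stereocentres, as one enantiomer and with two different aryl groups, on a small skeleton that offers only C–O and C–H bonds as handles. The strategy rests on the position of C6 and C8: both hang on the C5–C1 edge and are joined to each other only through O7, so deleting O7 and bonding C8 to C6 turns ring 2 into a cyclobutanone C1–C8(=O)–C6–C5 fused to ring 1. Such a cyclobutanone is the (2+2) adduct of an ArB-substituted ketene equivalent with the C1=C5 double bond of a 2-aryl-2,5-dihydrofuran, and a Baeyer–Villiger oxidation puts O7 back.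

## Retrosynthetic reasoning

**17 to 16.** The phenol is unmasked last. No skeletal bond is cut; the gain is that every earlier step runs without an acidic, oxidisable phenol. The forward step must remove one O-benzyl group without touching the two benzylic ring ethers.

**16 to 15 to 14.** C8 is a methylene in 16, but an oxygen insertion leaves it as a carbonyl. 16 is therefore traced to lactol 15 and lactone 14; only the oxidation level of C8 changes. Forward, a partial hydride reduction and an ionic deoxygenation of the lactol are needed, mild enough to leave C2–O3 and C6–O7 intact.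

**14 to 13.** The C6–O7 bond is cut and C6 is joined to C8, the retron of a Baeyer–Villiger oxidation. This gives cyclobutanone 13 (in bicyclo[3.2.0]heptane numbering the ketone is C6, ArB sits on C7 and ArA on C4, next to the bridgehead that carries the carbonyl). The cut is at C6–O7 and not at C8–O7 because C6, secondary and benzylic, is the carbon that migrates to oxygen. Migration goes with retention, so the configuration of C6 in the target is that of the cyclobutanone.

**13 to 10 and 3.** 13 is cut at C1–C8 and C5–C6, the two bonds that attach the C8–C6 unit to the C1–C5 edge. The pieces are (S)-dihydrofuran 10, whose C1=C5 double bond is the 2π partner, and keteniminium ion 11 (C8 the iminium carbon, C6 bearing ArB), made in the flask from amide 3; the adduct is iminium salt 12, hydrolysed to 13. This cut removes one ring, two C–C bonds and three stereocentres (C1, C5, C6) at once and leaves a precursor with one stereocentre, C2. The forward reaction must bond C8 to C1 and C6 to C5 (not the reverse), on the alkene face opposite ArA, and place ArB exo.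

**3 to 1.** Amide 3 is the dimethylamide of acid 1, reached through acid chloride 2; one C–N bond by standard acylation.

**10 to 8 and 9.** 10 is cut at the C2–aryl bond, giving aryl triflate 8 and 2,3-dihydrofuran 9, joined by an asymmetric Heck reaction. This is the only step in which a chiral catalyst sets absolute configuration; all other stereocentres are relayed from C2. The catalyst must also release the product before the double bond moves into conjugation with oxygen, because the isolated C1=C5 bond is needed.

**8 to 7 to 5 to 4.** Triflate 8 comes from phenol 7. Phenol 7 comes from benzaldehyde 5 by oxidative replacement of the formyl group through formate 6 (a C–C bond is cut). 5 comes from the commercial hydroxy aldehyde 4 by O-benzylation. The formyl group serves only as a placeholder for the oxygen that becomes the triflate.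

## Alternatives that were turned down

**Alternative 1:** Conjugate addition–aldol on a chiral butenolide.
- Disconnection: C5–C6 and C1–C2, with ring 2 opened to a γ-lactone whose carbonyl is C8 and whose acetal carbon is C4.
- Forward key step: the 2-lithio derivative (n-BuLi) of dithiane A2, 2-(3,4,5-trimethoxyphenyl)-1,3-dithiane, adds to the β-carbon of butenolide A1, (5R)-5-(l-menthyloxy)furan-2(5H)-one. The lactone enolate is trapped by aldehyde 5 to give the 3,4-trans-4,5-trans adduct A3.
- For: a convergent three-component union; the menthyloxy acetal directs both new ring substituents trans; there is no regiochemical question. On the certainty of the C–C bond formation and on the absolute configuration at C1 and C5 it is stronger than the chosen route.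
- Against: A3 contains no ring of the target and four oxygenated carbons at the wrong oxidation level.
  - The dithiane must be hydrolysed next to two electron-rich arenes and the C6 ketone reduced with control of configuration.
  - Lactone C8 and acetal C4 must both be reduced, and two ethers closed with the right oxygen on the right carbon.
  - The C2 carbinol configuration from the aldol is not controlled and would have to be corrected in an acid-mediated closure that equilibrates exo and endo aryl isomers.
- Comparison: the sequence after the key step would be roughly twice as long. The chosen route offers a key step that delivers a ring, the oxidation pattern and three stereocentres together, with four steps left to the target.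

**Alternative 2:** Norrish–Yang photocyclisation.
- Disconnection: C1–C2 of ring 1.
- Forward key step: irradiation of furanone A4, (4R,5S)-4-({[3-(benzyloxy)-4,5-dimethoxybenzyl]oxy}methyl)-5-(3,4,5-trimethoxyphenyl)oxolan-3-one. The excited C1 carbonyl abstracts the benzylic hydrogen at C2 through the chain C5–C4–O3–C2, and the 1,5-biradical recombines to the bridgehead alcohol A5, the 1-hydroxy derivative of 16.
- For: reagent-free and neutral; it closes the hindered C1–C2 bond and ring 1 in one operation. The atom γ to the carbonyl is O3, so the usual competing γ-abstraction is absent.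
- Against:
  - C2 arises from recombination of a conformationally mobile biradical, so exo versus endo ArA is not controlled; in the chosen route C2 is set by catalysis before anything else.
  - The ketone is α-alkoxy on the C8 side and prone to α-cleavage, and two trioxygenated arenes can quench the excited carbonyl by charge transfer.
  - A5 carries a tertiary hydroxyl on C1 that the target lacks; a radical deoxygenation of a hindered bridgehead alcohol adds two steps.
  - A4 itself must be made as one enantiomer, with C5 labile next to the ketone.
- Comparison: it is leaner in bond-forming events but weaker on stereocontrol and on functional-group economy.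

**Alternative 3:** Titanocene epoxide radical cascade.
- Disconnection: C1–C5 and C6–O7.
- Forward key step: Cp2TiCl (trivalent titanium) opens the terminal C1–C8 epoxide of epoxy ether A6, (2S)-2-[(R)-[3-(benzyloxy)-4,5-dimethoxyphenyl]{[(2E)-3-(3,4,5-trimethoxyphenyl)prop-2-en-1-yl]oxy}methyl]oxirane, at C1. The C1 radical cyclises 5-exo onto the cinnamyl double bond (C1–C5, ring 1). Iodine then makes benzylic C6 electrophilic and the titanium alkoxide on O7 closes ring 2. The product A7 is identical with 16.
- For: the shortest way. Both rings form in one flask from an aryl vinyl carbinol epoxide and a cinnamyl bromide, and no carbonyl has to be removed afterwards. On step economy it is clearly stronger than the chosen route.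
- Against:
  - C5 is set by the conformational preference of a radical 5-exo transition state and C6 by a cation-like closure at elevated temperature, so the C1/C5 relation and the aryl orientation at C6 are under weaker control.
  - Premature reduction of the C6 radical should give monocyclic by-products.
  - Stoichiometric titanocene is needed, and the single enantiomer comes from a kinetic-resolution epoxidation that discards half of the material.
- Comparison: the chosen route has a defined control element for each stereocentre (catalyst for C2, suprafacial addition anti to ArA for C1 and C5, equilibration then stereoretentive migration for C6). Because it is short and uses known chemistry, this alternative is kept as the fallback for the key step.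

Key step: step 6

## Route

Step 1
Reactants: 1 3,4,5-trimethoxyphenylacetic acid
Product: 3 N,N-dimethyl-2-(3,4,5-trimethoxyphenyl)acetamide, via acid chloride 2 (not isolated)
Conditions: (COCl)2, DMF (cat.), CH2Cl2, 0 °C to rt; then Me2NH (2 M in THF, excess), 0 °C
Reagents that add atoms: dimethylamine, CNC
Why: Acyl substitution through the acid chloride is a standard amidation; the tertiary dimethylamide is the substrate class that forms keteniminium salts on activation.

Step 2
Reactants: 4 3-hydroxy-4,5-dimethoxybenzaldehyde
Product: 5 3-(benzyloxy)-4,5-dimethoxybenzaldehyde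
Conditions: BnBr, K2CO3, DMF, 60 °C
Reagents that add atoms: benzyl bromide, BrCc1ccccc1
Why: Williamson etherification of the phenoxide; the benzyl ether should survive peracid, triflic anhydride, amine bases and hydride reagents and is removed only at the end.

Step 3
Reactants: 5 3-(benzyloxy)-4,5-dimethoxybenzaldehyde
Product: 7 3-(benzyloxy)-4,5-dimethoxyphenol, via aryl formate 6 (not isolated)
Conditions: mCPBA, CH2Cl2, 0 to 40 °C; aq. NaHCO3 wash; then K2CO3 (cat.), MeOH, rt
Reagents that add atoms: 3-chloroperoxybenzoic acid (mCPBA), OOC(=O)c1cccc(Cl)c1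
Why: Dakin-type Baeyer–Villiger oxidation: the aryl group, activated by the para-methoxy group, should migrate in preference to hydride to give formate 6, which is methanolysed to the phenol.

Step 4
Reactants: 7 3-(benzyloxy)-4,5-dimethoxyphenol
Product: 8 3-(benzyloxy)-4,5-dimethoxyphenyl trifluoromethanesulfonate
Conditions: Tf2O, pyridine, CH2Cl2, 0 °C
Reagents that add atoms: trifluoromethanesulfonic anhydride, O=S(=O)(OS(=O)(=O)C(F)(F)F)C(F)(F)F
Why: O-Sulfonylation of a phenol; the triflate is the leaving group that gives the cationic aryl–palladium intermediate needed for an enantioselective Heck reaction.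

Step 5
Reactants: 8 3-(benzyloxy)-4,5-dimethoxyphenyl trifluoromethanesulfonate; 9 2,3-dihydrofuran
Product: 10 (2S)-2-[3-(benzyloxy)-4,5-dimethoxyphenyl]-2,5-dihydrofuran
Conditions: Pd2(dba)3 (3 mol%), (R)-4-tert-butyl-2-[2-(diphenylphosphanyl)phenyl]-4,5-dihydrooxazole (7 mol%), iPr2NEt, 9 (5 equiv), THF, 65 °C
Reagents that add atoms: none
Why: Asymmetric intermolecular Heck reaction: oxidative addition of 8 to zerovalent palladium gives a cationic aryl–palladium complex that inserts the enol ether double bond of 9 with the aryl group going to the carbon next to oxygen, and β-hydride elimination away from that carbon gives the 2,5-dihydrofuran. The P,N-ligand sets C2 in the insertion step and lets the alkene dissociate before re-insertion, so the double bond should stay at C1=C5.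

Step 6
Reactants: 3 N,N-dimethyl-2-(3,4,5-trimethoxyphenyl)acetamide; 10 (2S)-2-[3-(benzyloxy)-4,5-dimethoxyphenyl]-2,5-dihydrofuran
Product: 13 (1R,4S,5S,7S)-4-[3-(benzyloxy)-4,5-dimethoxyphenyl]-7-(3,4,5-trimethoxyphenyl)-3-oxabicyclo[3.2.0]heptan-6-one (cis-fused; both aryl groups exo), via keteniminium triflate 11 (not isolated), via cyclobutaniminium triflate 12 (not isolated)
Conditions: 3 (1.5 equiv), Tf2O (1.4 equiv), ClCH2CH2Cl, −20 °C; then 10 (1.0 equiv), 2,4,6-collidine (1.6 equiv, slow addition), −20 to 80 °C; then aq. NaHCO3, rt; DBU (cat.), CH2Cl2, rt if the endo-aryl epimer remains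
Reagents that add atoms: water, O
Why: Tf2O activates amide 3 at oxygen and collidine removes the benzylic proton to give keteniminium triflate 11, whose sp carbon C8 is strongly electrophilic. The C1=C5 π bond of 10 attacks C8 to form C1–C8, and the enamine carbon C6 then collapses onto the cationic C5 to form C5–C6, a stepwise but suprafacial (2+2) cycloaddition that gives iminium salt 12 and, after hydrolysis, ketone 13; the closest known reaction type is the (2+2) cycloaddition of keteniminium salts from tertiary amides with unactivated cis-cycloalkenes and allyl ethers. The cyclobutane is closed in the second bond formation by a 4-exo-type recombination of the two ends of the 1,4-dipole (enamine C6 onto cation C5), and the five-membered ring forces a cis fusion. C1 and C5 are set together by approach of 11 to the alkene face opposite ArA, the only substituent on the ring, so that C8 ends up trans to ArA. C6 is not set kinetically: it is benzylic and α to the iminium and later the ketone, and equilibration through the enamine of 12 or the enol of 13 should place ArB on the convex (exo) face. The step needs regiocontrol (C8 to C1, C6 to C5), anti facial selectivity and the exo aryl group; regiocontrol rests on positive charge developing more easily at C5, flanked by the C4 methylene, than at C1, flanked by C2 with its oxygen and aryl substituents, and on the ArB-bearing terminus closing on the carbon remote from ArA. This bias is modest and is the main uncertainty of the route. Amide and Tf2O are combined before 10 is added so that no free anhydride meets the acid-sensitive allylic benzylic ether, and 10 is the limiting component.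

Step 7
Reactants: 13 (1R,4S,5S,7S)-4-[3-(benzyloxy)-4,5-dimethoxyphenyl]-7-(3,4,5-trimethoxyphenyl)-3-oxabicyclo[3.2.0]heptan-6-one
Product: 14 (1S,2S,5R,6S)-2-[3-(benzyloxy)-4,5-dimethoxyphenyl]-6-(3,4,5-trimethoxyphenyl)-3,7-dioxabicyclo[3.3.0]octan-8-one
Conditions: mCPBA, NaHCO3, CH2Cl2, 0 °C to rt
Reagents that add atoms: 3-chloroperoxybenzoic acid (mCPBA), OOC(=O)c1cccc(Cl)c1
Why: Baeyer–Villiger oxidation of a strained cyclobutanone, fast at low temperature; the secondary benzylic C6 should migrate in preference to C1, which is deactivated by the β-oxygen on C2, so O7 enters between C8 and C6. Migration proceeds with retention, so the exo configuration of C6 is carried into ring 2.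

Step 8
Reactants: 14 (1S,2S,5R,6S)-2-[3-(benzyloxy)-4,5-dimethoxyphenyl]-6-(3,4,5-trimethoxyphenyl)-3,7-dioxabicyclo[3.3.0]octan-8-one
Product: 15 (1S,2S,5R,6S)-2-[3-(benzyloxy)-4,5-dimethoxyphenyl]-6-(3,4,5-trimethoxyphenyl)-3,7-dioxabicyclo[3.3.0]octan-8-ol (both C8 epimers)
Conditions: iBu2AlH (1.2 equiv), CH2Cl2, −78 °C; aq. potassium sodium tartrate
Reagents that add atoms: none
Why: Partial reduction of a γ-lactone: at −78 °C the tetrahedral aluminium hemiacetal should persist until work-up and give the lactol; the ethers are inert.

Step 9
Reactants: 15 (1S,2S,5R,6S)-2-[3-(benzyloxy)-4,5-dimethoxyphenyl]-6-(3,4,5-trimethoxyphenyl)-3,7-dioxabicyclo[3.3.0]octan-8-ol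
Product: 16 (1R,2S,5R,6S)-2-[3-(benzyloxy)-4,5-dimethoxyphenyl]-6-(3,4,5-trimethoxyphenyl)-3,7-dioxabicyclo[3.3.0]octane
Conditions: Et3SiH, BF3·OEt2, CH2Cl2, −78 to −40 °C; aq. NaHCO3 quench
Reagents that add atoms: none
Why: Ionic deoxygenation of a lactol: BF3 ionises the hemiacetal to a cyclic oxocarbenium ion at C8, which takes hydride from the silane; C8 is not stereogenic. The low temperature is chosen so that the lactol ionises well before the benzylic ethers C2–O3 and C6–O7 (the change of descriptor at C1 is only a change of CIP priorities).

Step 10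
Reactants: 16 (1R,2S,5R,6S)-2-[3-(benzyloxy)-4,5-dimethoxyphenyl]-6-(3,4,5-trimethoxyphenyl)-3,7-dioxabicyclo[3.3.0]octane
Product: 17 (1R,2S,5R,6S)-2-(3-hydroxy-4,5-dimethoxyphenyl)-6-(3,4,5-trimethoxyphenyl)-3,7-dioxabicyclo[3.3.0]octane (CNP0181235.1)
Conditions: H2 (1 atm), 10% Pd/C (palladium on carbon), EtOAc, rt
Reagents that add atoms: none
Why: Hydrogenolysis of an aryl benzyl ether; under neutral conditions at atmospheric pressure this O–CH2Ph bond should be cleaved well before the dialkyl benzylic ethers of the core, and the reaction is stopped after one equivalent of hydrogen.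

## Compound list

1 | 3,4,5-trimethoxyphenylacetic acid | COc1cc(CC(=O)O)cc(OC)c1OC | starting material
2 | 3,4,5-trimethoxyphenylacetyl chloride | COc1cc(CC(=O)Cl)cc(OC)c1OC | intermediate (not isolated)
3 | N,N-dimethyl-2-(3,4,5-trimethoxyphenyl)acetamide | CN(C)C(=O)Cc1cc(OC)c(OC)c(OC)c1 | intermediate
4 | 3-hydroxy-4,5-dimethoxybenzaldehyde | COc1cc(C=O)cc(O)c1OC | starting material
5 | 3-(benzyloxy)-4,5-dimethoxybenzaldehyde | COc1cc(C=O)cc(OCc2ccccc2)c1OC | intermediate
6 | 3-(benzyloxy)-4,5-dimethoxyphenyl formate | COc1cc(OC=O)cc(OCc2ccccc2)c1OC | intermediate (not isolated)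
7 | 3-(benzyloxy)-4,5-dimethoxyphenol | COc1cc(O)cc(OCc2ccccc2)c1OC | intermediate
8 | 3-(benzyloxy)-4,5-dimethoxyphenyl trifluoromethanesulfonate | COc1cc(OS(=O)(=O)C(F)(F)F)cc(OCc2ccccc2)c1OC | intermediate
9 | 2,3-dihydrofuran | C1=COCC1 | starting material
10 | (2S)-2-[3-(benzyloxy)-4,5-dimethoxyphenyl]-2,5-dihydrofuran | C1=C[C@@H](c2cc(OCc3ccccc3)c(OC)c(OC)c2)OC1 | intermediate
11 | N,N-dimethyl-2-(3,4,5-trimethoxyphenyl)ethen-1-iminium (keteniminium) trifluoromethanesulfonate | C[N+](C)=C=Cc1cc(OC)c(OC)c(OC)c1.[O-]S(=O)(=O)C(F)(F)F | intermediate (not isolated)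
12 | N,N-dimethyliminium trifluoromethanesulfonate of ketone 13 (same configuration; the C6 epimer may be present and converges on equilibration) | C[N+](C)=C1[C@H](c3cc(OC)c(OC)c(OC)c3)[C@H]2CO[C@H](c3cc(OCc4ccccc4)c(OC)c(OC)c3)[C@@H]12.[O-]S(=O)(=O)C(F)(F)F | intermediate (not isolated)
13 | (1R,4S,5S,7S)-4-[3-(benzyloxy)-4,5-dimethoxyphenyl]-7-(3,4,5-trimethoxyphenyl)-3-oxabicyclo[3.2.0]heptan-6-one | O=C1[C@H](c3cc(OC)c(OC)c(OC)c3)[C@H]2CO[C@H](c3cc(OCc4ccccc4)c(OC)c(OC)c3)[C@@H]12 | intermediate
14 | (1S,2S,5R,6S)-2-[3-(benzyloxy)-4,5-dimethoxyphenyl]-6-(3,4,5-trimethoxyphenyl)-3,7-dioxabicyclo[3.3.0]octan-8-one | O=C1O[C@H](c3cc(OC)c(OC)c(OC)c3)[C@H]2CO[C@H](c3cc(OCc4ccccc4)c(OC)c(OC)c3)[C@@H]12 | intermediate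
15 | (1S,2S,5R,6S)-2-[3-(benzyloxy)-4,5-dimethoxyphenyl]-6-(3,4,5-trimethoxyphenyl)-3,7-dioxabicyclo[3.3.0]octan-8-ol, both C8 epimers | OC1O[C@H](c3cc(OC)c(OC)c(OC)c3)[C@H]2CO[C@H](c3cc(OCc4ccccc4)c(OC)c(OC)c3)[C@@H]12 | intermediate
16 | (1R,2S,5R,6S)-2-[3-(benzyloxy)-4,5-dimethoxyphenyl]-6-(3,4,5-trimethoxyphenyl)-3,7-dioxabicyclo[3.3.0]octane | COc1cc([C@H]2OC[C@H]3[C@@H]2CO[C@@H]3c2cc(OC)c(OC)c(OC)c2)cc(OCc2ccccc2)c1OC | intermediate
17 | (1R,2S,5R,6S)-2-(3-hydroxy-4,5-dimethoxyphenyl)-6-(3,4,5-trimethoxyphenyl)-3,7-dioxabicyclo[3.3.0]octane | COc1cc([C@H]2OC[C@H]3[C@@H]2CO[C@@H]3c2cc(OC)c(OC)c(OC)c2)cc(O)c1OC | target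

## Step count and least certain steps

Total: 10 steps. Longest linear sequence: 9 steps (4 to 17, steps 2–10); step 1 is a one-step branch.

**Step 6 (key step).**
- What may go wrong: insufficient regiocontrol in the first C–C bond formation, since the two alkene carbons differ only through the remote ArA group, so that the iminium carbon also bonds to C5. In addition, the alkene is deactivated by two allylic C–O bonds, so acid-induced ring opening or aromatisation of the dihydrofuran and self-condensation of the keteniminium ion may outrun the cycloaddition.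
- Fallback: a different disconnection (C1–C5 and C6–O7 by a titanocene radical cascade). It sets out from 5 and returns at 16, bypassing 6–15.
  - Aldehyde 5 is treated with vinylmagnesium bromide (THF, 0 °C) to give the racemic allylic alcohol F1.
  - A kinetic-resolution Sharpless epoxidation (Ti(OiPr)4, D-(−)-diisopropyl tartrate, tBuOOH 0.6 equiv, 4 Å sieves, CH2Cl2, −20 °C) should epoxidise the (S)-enantiomer to the erythro epoxy alcohol F2; the carbinol centre of F2 is the future C2.
  - Commercial (E)-3-(3,4,5-trimethoxyphenyl)prop-2-en-1-ol is converted with PBr3 (Et2O, 0 °C) into the cinnamyl bromide F3.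
  - Alkylation of F2 with F3 (NaH, THF/DMF, 0 °C) gives the epoxy ether F4.
  - Cp2TiCl, made from Cp2TiCl2 and zinc dust in THF, then opens the epoxide; the C1 radical closes ring 1 onto the cinnamyl double bond, and addition of iodine with warming closes ring 2 to give 16. The epoxide stereocentre is destroyed in the radical step and does not matter.

**Step 5.**
- What may go wrong: slow oxidative addition of the electron-rich triflate with catalyst decay, partial migration of the double bond into conjugation with the ring oxygen, and incomplete enantioselectivity.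
- Fallback: the C2–aryl bond comes from a carbonyl addition and the ring from metathesis. It sets out from 5 and returns at 10; steps 3 and 4 are then not needed.
  - Aldehyde 5 is vinylated to the racemic allylic alcohol F1 as above.
  - Resolution with immobilised Candida antarctica lipase B and vinyl acetate (tert-butyl methyl ether, rt) should acylate the (R)-enantiomer to the acetate F6 and leave the (S)-alcohol F5.
  - O-Allylation (NaH, allyl bromide, THF, 0 °C to rt) gives the allyl ether F7.
  - Ring-closing metathesis with the second-generation Grubbs catalyst (CH2Cl2, 40 °C) closes the 2,5-dihydrofuran 10 with loss of ethene.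

**Step 9.**
- What may go wrong: ionisation of the benzylic ether bonds C6–O7 or C2–O3 by BF3, leading to epimerisation towards endo-aryl isomers or to reductive ring opening by the silane; over-reduction in step 8 would add to the loss.
- Fallback: the C8–O7 bond is formed by displacement instead of hydride delivery to an oxocarbenium ion. It sets out from 14 and returns at 16, bypassing 15.
  - Lactone 14 is reduced with LiAlH4 (THF, 0 °C) to the diol F8.
  - Treatment with MsCl (1.05 equiv) in pyridine (0 °C to rt) sulfonylates the primary hydroxyl to the methanesulfonate F9, which should close ring 2 by 5-exo-tet attack of the C6 hydroxyl on C8 to give 16.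
  - The C6–O bond is never broken, so its configuration is kept, and no Lewis acid is present.

## Further compounds

F1 | step 6 | rac-1-[3-(benzyloxy)-4,5-dimethoxyphenyl]prop-2-en-1-ol | C=CC(O)c1cc(OCc2ccccc2)c(OC)c(OC)c1
F2 | step 6 | (R)-[3-(benzyloxy)-4,5-dimethoxyphenyl][(2S)-oxiran-2-yl]methanol | C1O[C@@H]1[C@H](O)c2cc(OCc3ccccc3)c(OC)c(OC)c2
F3 | step 6 | 5-[(1E)-3-bromoprop-1-en-1-yl]-1,2,3-trimethoxybenzene | COc1cc(/C=C/CBr)cc(OC)c1OC
F4 | step 6 | (2S)-2-[(R)-[3-(benzyloxy)-4,5-dimethoxyphenyl]{[(2E)-3-(3,4,5-trimethoxyphenyl)prop-2-en-1-yl]oxy}methyl]oxirane | C1O[C@@H]1[C@H](OC/C=C/c2cc(OC)c(OC)c(OC)c2)c3cc(OCc4ccccc4)c(OC)c(OC)c3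
F5 | step 5 | (1S)-1-[3-(benzyloxy)-4,5-dimethoxyphenyl]prop-2-en-1-ol | C=C[C@H](O)c1cc(OCc2ccccc2)c(OC)c(OC)c1
F6 | step 5 | (1R)-1-[3-(benzyloxy)-4,5-dimethoxyphenyl]prop-2-en-1-yl acetate | C=C[C@@H](OC(C)=O)c1cc(OCc2ccccc2)c(OC)c(OC)c1
F7 | step 5 | 1-(benzyloxy)-2,3-dimethoxy-5-[(1S)-1-(prop-2-en-1-yloxy)prop-2-en-1-yl]benzene | C=C[C@H](OCC=C)c1cc(OCc2ccccc2)c(OC)c(OC)c1
F8 | step 9 | (S)-{(3R,4R,5S)-5-[3-(benzyloxy)-4,5-dimethoxyphenyl]-4-(hydroxymethyl)oxolan-3-yl}(3,4,5-trimethoxyphenyl)methanol | OC[C@@H]1[C@@H](c2cc(OCc3ccccc3)c(OC)c(OC)c2)OC[C@@H]1[C@H](O)c1cc(OC)c(OC)c(OC)c1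
F9 | step 9 | {(2S,3R,4R)-2-[3-(benzyloxy)-4,5-dimethoxyphenyl]-4-[(S)-hydroxy(3,4,5-trimethoxyphenyl)methyl]oxolan-3-yl}methyl methanesulfonate | CS(=O)(=O)OC[C@@H]1[C@@H](c2cc(OCc3ccccc3)c(OC)c(OC)c2)OC[C@@H]1[C@H](O)c1cc(OC)c(OC)c(OC)c1
A1 | alternative 1 | (5R)-5-{[(1R,2S,5R)-5-methyl-2-(propan-2-yl)cyclohexyl]oxy}furan-2(5H)-one | O=C1C=C[C@H](O[C@@H]2C[C@H](C)CC[C@H]2C(C)C)O1
A2 | alternative 1 | 2-(3,4,5-trimethoxyphenyl)-1,3-dithiane | COc1cc(C2SCCCS2)cc(OC)c1OC
A3 | alternative 1 | 3-[(3-benzyloxy-4,5-dimethoxyphenyl)(hydroxy)methyl]-4-[2-(3,4,5-trimethoxyphenyl)-1,3-dithian-2-yl]-5-(l-menthyloxy)oxolan-2-one (3,4-trans, 4,5-trans) | O=C1O[C@@H](O[C@@H]2C[C@H](C)CC[C@H]2C(C)C)[C@H](C2(c3cc(OC)c(OC)c(OC)c3)SCCCS2)[C@H]1[C@H](O)c1cc(OCc2ccccc2)c(OC)c(OC)c1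
A4 | alternative 2 | (4R,5S)-4-({[3-(benzyloxy)-4,5-dimethoxybenzyl]oxy}methyl)-5-(3,4,5-trimethoxyphenyl)oxolan-3-one | O=C1CO[C@H](c2cc(OC)c(OC)c(OC)c2)[C@H]1COCc1cc(OC)c(OC)c(OCc2ccccc2)c1
A5 | alternative 2 | 2-[3-(benzyloxy)-4,5-dimethoxyphenyl]-6-(3,4,5-trimethoxyphenyl)-3,7-dioxabicyclo[3.3.0]octan-1-ol (1-hydroxy derivative of 16) | COc1cc([C@H]2OC[C@H]3[C@]2(O)CO[C@@H]3c2cc(OC)c(OC)c(OC)c2)cc(OCc2ccccc2)c1OC
A6 | alternative 3 | (2S)-2-[(R)-[3-(benzyloxy)-4,5-dimethoxyphenyl]{[(2E)-3-(3,4,5-trimethoxyphenyl)prop-2-en-1-yl]oxy}methyl]oxirane (same compound as F4) | C1O[C@@H]1[C@H](OC/C=C/c2cc(OC)c(OC)c(OC)c2)c3cc(OCc4ccccc4)c(OC)c(OC)c3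
A7 | alternative 3 | (1R,2S,5R,6S)-2-[3-(benzyloxy)-4,5-dimethoxyphenyl]-6-(3,4,5-trimethoxyphenyl)-3,7-dioxabicyclo[3.3.0]octane (same compound as 16) | COc1cc([C@H]2OC[C@H]3[C@@H]2CO[C@@H]3c2cc(OC)c(OC)c(OC)c2)cc(OCc2ccccc2)c1OC
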